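## Plan

Target ring locants: C1 (C=O next to the carbinol), C2 (gem-diprenyl), C3 (C=O), C4 (isobutyryl-bearing), C5 (enol), C6 (carbinol, S).

- **Cuts:** two helpers come off first, namely ethyl on the C5 enol oxygen and trimethylsilyl on the C6 oxygen. The ring is then cut at C5–C6 and C3–C4 together. This gives 3,3,5-triprenylfuran-2,4-dione (as its silyl enol ether) and the acyl ynol ether 1-ethoxy-4-methylpent-1-yn-3-one.
- **Enabling feature:** the C6 carbinol oxygen lies 1,4 across the ring from the C3 carbonyl carbon, so O–C6–C1–C2–C3 can be stored as a five-membered β-keto lactone. In that lactone C6 is the only enolisable carbon, and C3 is an acyl donor whose leaving group is the oxygen the target keeps. C4=C5(OH) with its acyl group is the hydrate of an acyl alkyne.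
- **Forward order:** tetronic acid ring, three prenylations, silyl enol ether, then the annulation (the carbocycle closes while the temporary lactone opens), then one hydrolysis.
- **Stereochemistry:** C6 is created in the annulation from a planar enolate under a chiral quaternary ammonium counter-ion. The racemic lactone centre made earlier is erased, so the route is stereoconvergent.

Key step: step 5

Assumption: the cinchonidinium cation is taken to expose the enolate face that leads to the (S)-carbinol (otherwise the pseudoenantiomeric cinchoninium phenoxide is used unchanged); the target is treated as the enol tautomer of its SMILES.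

## Route

Step 1
Reactants: 1 tetronic acid (furan-2,4(3H,5H)-dione); 2 prenyl acetate (3-methylbut-2-enyl acetate)
Product: 4 3,3-bis(3-methylbut-2-enyl)furan-2,4(3H,5H)-dione, via 3-prenyltetronic acid 3 (not isolated)
Conditions: 2 (2.3 equiv), Pd(PPh3)4 (5 mol %), THF, 55 °C
Reagents that add atoms: none
Why: Tsuji–Trost allylation, in which the acidic tetronic acid is deprotonated by the acetate released on ionisation, the soft tetronate attacks the prenyl–palladium cation at its unsubstituted terminus, any O-prenyl tetronate is re-ionised by zerovalent palladium, and the material should drain through 3 into the non-ionisable C3-quaternary dione 4.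

Step 2
Reactants: 4 3,3-diprenylfuran-2,4-dione; 5 prenyl bromide (1-bromo-3-methylbut-2-ene)
Product: 7 rac-3,3,5-tris(3-methylbut-2-enyl)furan-2,4(3H,5H)-dione, via lithium 5-oxo-4,4-diprenyl-4,5-dihydrofuran-3-olate 6 (not isolated)
Conditions: LiHMDS (1.05 equiv), THF, −78 °C; 5 (1.1 equiv), −78 to −20 °C
Reagents that add atoms: none
Why: Kinetic enolate alkylation, in which the C5 methylene is the only acidic site because C3 is quaternary, and the allylic bromide should C-alkylate enolate 6 (SN2) to give a racemate whose centre is flattened again in step 3.

Step 3
Reactants: 7 rac-3,3,5-triprenylfuran-2,4-dione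
Product: 9 3,3,5-tris(3-methylbut-2-enyl)-4-(trimethylsilyloxy)furan-2(3H)-one, via lithium 5-oxo-2,4,4-triprenyl-4,5-dihydrofuran-3-olate 8 (not isolated)
Conditions: LiHMDS (1.1 equiv), THF, −78 °C; TMSCl, −78 to 0 °C; pentane, filtration (non-aqueous work-up)
Reagents that add atoms: chlorotrimethylsilane, C[Si](C)(C)Cl
Why: Silyl enol ether formation by O-silylation of the only possible enolate stores the nucleophile in a neutral, proton-free form that a catalytic Lewis base can release in step 5.

Step 4
Reactants: 10 ethoxyacetylene; 11 N-methoxy-N-methylisobutyramide
Product: 13 1-ethoxy-4-methylpent-1-yn-3-one, via lithium ethoxyacetylide 12 (not isolated)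
Conditions: n-BuLi, THF, −78 °C; 11, −78 to −20 °C; cold aq NH4Cl
Reagents that add atoms: none
Why: Weinreb ketone synthesis, in which the acetylide adds once and the chelated tetrahedral adduct survives until the quench, so that no tertiary alcohol should form.

Step 5
Reactants: 9 silyl enol ether of the triprenyl lactone; 13 1-ethoxy-4-methylpent-1-yn-3-one
Product: 18 (6S)-5-ethoxy-4-(2-methylpropanoyl)-2,2,6-tris(3-methylbut-2-enyl)-6-(trimethylsilyloxy)cyclohex-4-ene-1,3-dione, via chiral ammonium enolate 14 (not isolated), via allenolate adduct 15 (not isolated), via oxygen-bridged alkoxide 16 (not isolated), via tertiary alkoxide 17 (not isolated)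
Conditions: 13 (1.2 equiv), O-allyl-N-(9-anthracenylmethyl)cinchonidinium phenoxide (10 mol %), 4 Å molecular sieves, toluene/THF, −60 to −40 °C
Reagents that add atoms: none
Why: Proposed new method: phenoxide removes the silyl group of 9 and leaves enolate 14 as a contact ion pair with the chiral cation; its only nucleophilic carbon (lactone C5) adds to the ethoxy-bearing alkyne carbon of 13, and, since the medium holds no proton source, allenolate 15 attacks through its central carbon the lactone carbonyl that sits 1,3 to the new quaternary carbon across the ring oxygen, giving bridged alkoxide 16, which breaks its C1–O7 bond to tertiary alkoxide 17; 17 takes the silyl group from PhOSiMe3 (or from 9) and so returns the catalyst. The closest known reaction type is the Hauser–Kraus annulation (lactone carbanion, Michael addition, Dieckmann closure on the lactone carbonyl through the same oxygen-bridged intermediate, also known with arynes, where an sp2 carbanion closes the ring), here joined to chiral ammonium phenoxide-catalysed Mukaiyama–Michael/acyl substitution cascades of silyl enolates and to catalytic asymmetric additions of alpha-oxygenated cyclic pronucleophiles to ynones; new are the furan-2,4-dione donor, the acyl ynol ether acceptor and the enantioselective form. The carbocycle closes by a 6-(enolexo)-exo-trig acyl substitution (5-exo-trig if counted through the oxygen bridge) and the five-membered lactone opens in the same event, so that the two alkyne carbons end up inserted between C5 and C2 of the lactone while the ring oxygen stays on carbon as the carbinol oxygen. The only stereocentre is fixed in the first C–C bond formation: 14 is planar, the racemic centre of 7 is gone, and the cinchonidinium cation bound at the enolate oxygen screens one face, so that the linear, sterically undemanding alkyne should approach the open face to give the (S) centre, whose four bonds are not touched afterwards. The step needs C- over O-attack (soft acceptor, O-adducts revert), 1,4- over 1,2-addition (the isopropyl group shields the ketone and the ethoxy group polarises the alkyne towards the desired carbon), a single enolate (lactone C3 is quaternary) and ring closure ahead of silylation of 15 or loss of ethoxide from it (closure is intramolecular through a five-membered array, whereas ethoxide loss is the reverse of a strongly downhill alkoxide addition to an ynone and should be slow at low temperature). The ethyl cap keeps the product from being a strongly acidic beta-triketone, which would otherwise protonate the enolate and stop turnover.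

Step 6
Reactants: 18 ethyl enol ether/silyl ether
Product: 19 (6S)-5,6-dihydroxy-4-(2-methylpropanoyl)-2,2,6-tris(3-methylbut-2-enyl)cyclohex-4-ene-1,3-dione (target)
Conditions: 0.5 M aq HCl, THF, 0 °C to rt
Reagents that add atoms: water, O
Why: Hydrolysis of a vinylogous ester by addition–elimination of water at C5, which the C3 ketone and the isobutyryl group doubly activate, together with cleavage of the labile tertiary trimethylsilyl ether at silicon, so both helpers should leave under conditions too mild for the prenyl groups or the C6–O bond to be affected.

## Compound list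

1 | tetronic acid | O=C1COC(=O)C1 | starting material
2 | prenyl acetate | CC(=O)OCC=C(C)C | starting material
3 | 3-prenyltetronic acid | OC1=C(CC=C(C)C)C(=O)OC1 | intermediate
4 | 3,3-diprenylfuran-2,4(3H,5H)-dione | O=C1COC(=O)C1(CC=C(C)C)CC=C(C)C | intermediate
5 | prenyl bromide | CC(C)=CCBr | starting material
6 | lithium 5-oxo-4,4-diprenyl-4,5-dihydrofuran-3-olate | [Li+].[O-]C1=COC(=O)C1(CC=C(C)C)CC=C(C)C | intermediate
7 | rac-3,3,5-triprenylfuran-2,4(3H,5H)-dione | O=C1C(CC=C(C)C)OC(=O)C1(CC=C(C)C)CC=C(C)C | intermediate
8 | lithium 5-oxo-2,4,4-triprenyl-4,5-dihydrofuran-3-olate | [Li+].[O-]C1=C(CC=C(C)C)OC(=O)C1(CC=C(C)C)CC=C(C)C | intermediate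
9 | 3,3,5-triprenyl-4-(trimethylsilyloxy)furan-2(3H)-one | C[Si](C)(C)OC1=C(CC=C(C)C)OC(=O)C1(CC=C(C)C)CC=C(C)C | intermediate
10 | ethoxyacetylene | C#COCC | starting material
11 | N-methoxy-N-methylisobutyramide | CC(C)C(=O)N(C)OC | starting material
12 | lithium ethoxyacetylide | [Li+].[C-]#COCC | intermediate
13 | 1-ethoxy-4-methylpent-1-yn-3-one | CCOC#CC(=O)C(C)C | intermediate
14 | 5-oxo-2,4,4-triprenyl-4,5-dihydrofuran-3-olate (anion shown, counter-ion is the catalyst cation) | [O-]C1=C(CC=C(C)C)OC(=O)C1(CC=C(C)C)CC=C(C)C | intermediate
15 | allenolate adduct, (5S) at the lactone carbon that bears prenyl and the 1-ethoxyallenyl unit | CCOC(=C=C([O-])C(C)C)[C@]1(CC=C(C)C)OC(=O)C(CC=C(C)C)(CC=C(C)C)C1=O | intermediate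
16 | (1S,4S)-3-ethoxy-2-isobutyryl-5-oxo-4,6,6-triprenyl-7-oxabicyclo[2.2.1]hept-2-en-1-olate | [O-][C@]12C(C(=O)C(C)C)=C(OCC)[C@](CC=C(C)C)(O1)C(=O)C2(CC=C(C)C)CC=C(C)C | intermediate
17 | (S)-tertiary alkoxide of the ring-switched cyclohexenedione | CC(C)=CCC1(CC=C(C)C)C(=O)C(C(=O)C(C)C)=C(OCC)[C@@]([O-])(CC=C(C)C)C1=O | intermediate
18 | (6S)-5-ethoxy-4-isobutyryl-2,2,6-triprenyl-6-(trimethylsilyloxy)cyclohex-4-ene-1,3-dione | CC(C)=CCC1(CC=C(C)C)C(=O)C(C(=O)C(C)C)=C(OCC)[C@@](O[Si](C)(C)C)(CC=C(C)C)C1=O | intermediate
19 | (6S)-5,6-dihydroxy-4-isobutyryl-2,2,6-triprenylcyclohex-4-ene-1,3-dione | CC(C)=CCC1(CC=C(C)C)C(=O)C(C(=O)C(C)C)=C(O)[C@@](O)(CC=C(C)C)C1=O | target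

## Count and risks

Total steps: 6. Longest linear sequence: 5 (steps 1, 2, 3, 5, 6).

**Step 5 (labelled).**
- The allenolate may be silylated, or may lose ethoxide, before it closes on the lactone.
- The enolate may react at oxygen, or the chiral cation may discriminate poorly between the enolate faces.
- The fallback uses known chemistry, sets out from prenyl bromide 5 and returns at 19.
- Commercial 2-methyl-1-(2,4,6-trihydroxyphenyl)propan-1-one F1 is C-prenylated three times with 5 (aq KOH, 0 °C), which dearomatises it to colupulone F2.
- The potassium enolate of F2 (KHMDS, THF, −78 °C) is hydroxylated at the prenyl-bearing ring carbon with (+)-(camphorsulfonyl)oxaziridine. This is an asymmetric enolate hydroxylation, and the antipode of the reagent is chosen after a trial.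
- Residual minor enantiomer is removed by chromatography on a chiral stationary phase to give 19.

**Step 1.**
- Attack may occur at the substituted terminus of the prenyl–palladium cation (reverse prenylation).
- The reaction may stall after one alkylation, or O-alkylation may persist.
- The fallback builds the ring around the quaternary carbon, sets out from 5 and returns at 4.
- Commercial ethyl 4-chloro-3-oxobutanoate F3 is alkylated twice at C2 with 5 (K2CO3, acetone) to ethyl 4-chloro-3-oxo-2,2-diprenylbutanoate F4.
- Heating F4 with catalytic NaI in xylene closes the lactone through the ester oxygen, with loss of the ethyl group as its chloride, and gives 4.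

**Step 2.**
- Proton exchange between product and enolate may lead to double alkylation at C5.
- The enolate may attack the reactive lactone of a second molecule.
- The fallback reverses the order of prenylation, sets out from 5 and returns at 7.
- Commercial 4-methoxyfuran-2(5H)-one F5 is deprotonated at C5 (LDA, THF, −78 °C) and alkylated with 5 to rac-4-methoxy-5-prenylfuran-2(5H)-one F6.
- Nucleophilic demethylation (LiCl, DMSO, heat, then acid) gives rac-5-prenyltetronic acid F7.
- F7 is doubly C3-prenylated with 2 under the conditions of step 1 to give 7.

Further compounds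
F1 | step 5 | 2-methyl-1-(2,4,6-trihydroxyphenyl)propan-1-one | CC(C)C(=O)c1c(O)cc(O)cc1O
F2 | step 5 | colupulone | CC(C)=CCC1=C(O)C(CC=C(C)C)(CC=C(C)C)C(=O)C(C(=O)C(C)C)=C1O
F3 | step 1 | ethyl 4-chloro-3-oxobutanoate | CCOC(=O)CC(=O)CCl
F4 | step 1 | ethyl 4-chloro-3-oxo-2,2-bis(3-methylbut-2-enyl)butanoate | CCOC(=O)C(CC=C(C)C)(CC=C(C)C)C(=O)CCl
F5 | step 2 | 4-methoxyfuran-2(5H)-one | COC1=CC(=O)OC1
F6 | step 2 | rac-4-methoxy-5-(3-methylbut-2-enyl)furan-2(5H)-one | COC1=CC(=O)OC1CC=C(C)C
F7 | step 2 | rac-5-(3-methylbut-2-enyl)tetronic acid | OC1=CC(=O)OC1CC=C(C)C
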